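**Plan**
Retrosynthesis: after removal of nine benzyl groups, the upper C ring is cut at C3–OH/C2–H (hydroboration of a 4-aryl-flav-2-ene) and at C2–aryl (cross-coupling of a lactone enol phosphate), which leads back to a 4-(catechin-8-yl)-7,8-dioxygenated chroman-2-one.
Enabling feature: O1 of the upper unit lies between C8a of the pyrogallol-type A ring and C2; taking it out contracts the pyran to a 3-arylindan-1-one whose only stereocentre is the diaryl methine (target C4), so a Baeyer–Villiger aryl shift puts O1 back (O1–C8a, O1–C2).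
The indanone is cut at C3–C3a (Rh-catalysed intramolecular aryl 1,4-addition of a 2'-boryl chalcone) and at the enone C=C (Claisen–Schmidt) to 8-formyl-penta-O-benzylcatechin and a 6'-bromo-2',3'-dialkoxyacetophenone.
Forward ring order: the catechin rings are bought; the cyclopentanone is closed by Rh, expanded to the six-membered lactone (future upper C ring) in the key step, and the B ring is attached last by Suzuki coupling.
Stereochemistry: lower unit from (+)-catechin; C4 by ligand control in the Rh cyclisation and carried unchanged through the oxygen insertion; C2 and C3 by syn hydroboration anti to the C4 aryl group.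

Key step: step 10

Assumption: one of the two MonoPhos antipodes is taken to favour the (3S)-indanone in step 9, and the minor C3 epimer, being a diastereomer, is removed by chromatography.

**Step 1**
Reactants: 1 (+)-catechin
Product: 2 5,7,3',4'-tetra-O-benzylcatechin
Conditions: BnBr (4.2 equiv), K2CO3, DMF, 0 °C → rt, Ar
Reagents that add atoms: benzyl bromide, BrCc1ccccc1
Why: Williamson etherification under carbonate alkylates only the four phenols (the secondary 3-OH is not deprotonated) and does not involve the catechin stereocentres.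

**Step 2**
Reactants: 2 5,7,3',4'-tetra-O-benzylcatechin
Product: 3 8-bromo-5,7,3',4'-tetra-O-benzylcatechin
Conditions: NBS (1.0 equiv), CH2Cl2, −78 °C → rt
Reagents that add atoms: N-bromosuccinimide, O=C1CCC(=O)N1Br
Why: Electrophilic aromatic bromination of 5,7-di-O-benzylated catechins with NBS at low temperature is known to occur selectively at C8, the C6 site between two benzyloxy groups being slower.

**Step 3**
Reactants: 3 8-bromo-5,7,3',4'-tetra-O-benzylcatechin
Product: 4 8-bromo-3,5,7,3',4'-penta-O-benzylcatechin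
Conditions: NaH, BnBr, DMF, 0 °C → rt
Reagents that add atoms: benzyl bromide, BrCc1ccccc1
Why: Williamson etherification of the secondary alkoxide; with every phenol capped there is no quinone-methide pathway for C2 epimerisation under base.

**Step 4**
Reactants: 4 8-bromo-3,5,7,3',4'-penta-O-benzylcatechin
Product: 6 8-formyl-3,5,7,3',4'-penta-O-benzylcatechin, via 8-lithio aryl species 5 (not isolated)
Conditions: n-BuLi (1.1 equiv), THF, −78 °C; DMF, −78 → 0 °C; H2O
Reagents that add atoms: N,N-dimethylformamide, CN(C)C=O (n-butyllithium, [Li]CCCC, supplies only the lithium of 5)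
Why: Bromine–lithium exchange at −78 °C is faster than benzylic or ortho deprotonation, and the aryllithium is formylated by DMF (Bouveault-type formylation), the hemiaminal collapsing on aqueous quench.

**Step 5**
Reactants: 7 2',3'-dihydroxyacetophenone
Product: 8 2',3'-bis(benzyloxy)acetophenone
Conditions: BnBr (2.4 equiv), K2CO3, DMF, 60 °C
Reagents that add atoms: benzyl bromide, BrCc1ccccc1
Why: Williamson etherification; warming overcomes the hydrogen bond of the 2'-OH to the carbonyl so that both phenols are capped.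

**Step 6**
Reactants: 8 2',3'-bis(benzyloxy)acetophenone
Product: 9 6'-bromo-2',3'-bis(benzyloxy)acetophenone
Conditions: NBS (1.05 equiv), MeCN, 0 °C → rt, dark
Reagents that add atoms: N-bromosuccinimide, O=C1CCC(=O)N1Br
Why: Electrophilic aromatic bromination under ionic conditions should go para to the in-plane 3'-benzyloxy group (C6'), since the flanked 2'-benzyloxy group is twisted and a weak donor, the orientation known for 2,3-dialkoxyaryl carbonyl compounds; the substitution pattern is to be confirmed by NOE/HMBC before use.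

**Step 7**
Reactants: 9 6'-bromo-2',3'-bis(benzyloxy)acetophenone; 6 8-formyl-3,5,7,3',4'-penta-O-benzylcatechin
Product: 11 (E)-1-[6-bromo-2,3-bis(benzyloxy)phenyl]-3-(penta-O-benzylcatechin-8-yl)prop-2-en-1-one, via aldol adduct 10 (not isolated)
Conditions: KOH (50% aq.), EtOH/THF, rt → 40 °C
Reagents that add atoms: none
Why: Claisen–Schmidt condensation: the methyl ketone enolate adds to the non-enolisable aldehyde and E1cB dehydration of the aldol, driven by conjugation with the trialkoxyaryl ring, should give the thermodynamically favoured E-enone.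

**Step 8**
Reactants: 11 (E)-1-[6-bromo-2,3-bis(benzyloxy)phenyl]-3-(penta-O-benzylcatechin-8-yl)prop-2-en-1-one
Product: 12 (E)-1-[2,3-bis(benzyloxy)-6-(pinacolboryl)phenyl]-3-(penta-O-benzylcatechin-8-yl)prop-2-en-1-one
Conditions: B2pin2, Pd(dppf)Cl2 (5 mol%), KOAc, 1,4-dioxane, 85 °C
Reagents that add atoms: bis(pinacolato)diboron, CC1(C)OB(OC1(C)C)B1OC(C)(C)C(C)(C)O1
Why: Miyaura borylation of the aryl bromide with the weak base KOAc, which leaves the enone and the benzyl ethers untouched and does not promote biaryl coupling.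

**Step 9**
Reactants: 12 (E)-1-[2,3-bis(benzyloxy)-6-(pinacolboryl)phenyl]-3-(penta-O-benzylcatechin-8-yl)prop-2-en-1-one
Product: 13 (3S)-6,7-bis(benzyloxy)-3-(penta-O-benzylcatechin-8-yl)indan-1-one
Conditions: [Rh(C2H4)2Cl]2 (2.5 mol%), MonoPhos (6 mol%) in the antipode that leads to the 3S product, aq. K3PO4 (1.5 M), toluene, rt → 40 °C
Reagents that add atoms: none
Why: Rh(I)-catalysed asymmetric intramolecular 1,4-addition (Hayashi–Miyaura type), a known route from 2'-boryl chalcones to 3-arylindan-1-ones: transmetallation gives an aryl–Rh species that inserts the tethered enone and closes the five-membered ring at C3–C3a, the phosphoramidite ligand choosing the enone face and so setting C3 (S).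

**Step 10**
Reactants: 13 (3S)-6,7-bis(benzyloxy)-3-(penta-O-benzylcatechin-8-yl)indan-1-one
Product: 15 (4S)-7,8-bis(benzyloxy)-4-(penta-O-benzylcatechin-8-yl)chroman-2-one, via Criegee adduct 14 (not isolated)
Conditions: mCPBA (2.5 equiv), Na2HPO4 (solid, excess), CH2Cl2, 0 °C → rt, dark
Reagents that add atoms: 3-chloroperbenzoic acid, OOC(=O)c1cccc(Cl)c1
Why: The peracid adds to the C1 carbonyl to give the tetrahedral Criegee adduct, in which the aryl carbon C7a, antiperiplanar to the O–O bond, shifts to oxygen as 3-chlorobenzoate leaves, so that one oxygen is inserted between C1 and C7a (the future O1–C2 and O1–C8a bonds). The closest known reaction is the Baeyer–Villiger oxidation of 1-indanones to 3,4-dihydrocoumarins. The six-membered lactone, which becomes the upper C ring, arises by one-atom ring expansion of the cyclopentanone through this 1,2-aryl shift and not by cyclisation of an open chain. No stereocentre is created; indanone C3 becomes lactone C4 unchanged because it lies outside the migrating bond and the buffered medium allows neither enolisation nor acid-induced aryl loss. The step needs aryl over CH2 migration, which the ortho-benzyloxy donor at C7 secures by raising the migratory aptitude of the aryl terminus well above that of a primary alkyl group. It also needs oxidation of the ketone in preference to the electron-rich lower A ring, which the phosphate buffer (no strong acid to promote arene hydroxylation), the low temperature and a limited excess of oxidant are meant to secure.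

**Step 11**
Reactants: 15 (4S)-7,8-bis(benzyloxy)-4-(penta-O-benzylcatechin-8-yl)chroman-2-one
Product: 17 (4S)-7,8-bis(benzyloxy)-4-(penta-O-benzylcatechin-8-yl)-4H-chromen-2-yl diphenyl phosphate, via potassium enolate 16 (not isolated)
Conditions: (PhO)2P(O)Cl (1.5 equiv), then KHMDS (1.3 equiv), THF/DMPU, −78 °C
Reagents that add atoms: diphenyl chlorophosphate, O=P(Cl)(Oc1ccccc1)Oc1ccccc1 (potassium hexamethyldisilazide, [K+].C[Si](C)(C)[N-][Si](C)(C)C, supplies only the potassium of 16)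
Why: Kinetic C3 enolisation and O-phosphorylation with the electrophile already present (ketene acetal phosphate formation as practised on lactones), the immediate trapping at −78 °C being meant to outrun ring opening of the aryl ester enolate; C4 is not deprotonated and keeps its configuration.

**Step 12**
Reactants: 18 4-bromocatechol
Product: 19 4-bromo-1,2-bis(benzyloxy)benzene
Conditions: BnBr (2.3 equiv), K2CO3, DMF, rt → 60 °C
Reagents that add atoms: benzyl bromide, BrCc1ccccc1
Why: Williamson etherification of both phenols.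

**Step 13**
Reactants: 19 4-bromo-1,2-bis(benzyloxy)benzene
Product: 20 2-[3,4-bis(benzyloxy)phenyl]-4,4,5,5-tetramethyl-1,3,2-dioxaborolane
Conditions: B2pin2, Pd(dppf)Cl2 (3 mol%), KOAc, 1,4-dioxane, 85 °C
Reagents that add atoms: bis(pinacolato)diboron, CC1(C)OB(OC1(C)C)B1OC(C)(C)C(C)(C)O1
Why: Miyaura borylation of an unhindered, electron-rich aryl bromide.

**Step 14**
Reactants: 17 (4S)-7,8-bis(benzyloxy)-4-(penta-O-benzylcatechin-8-yl)-4H-chromen-2-yl diphenyl phosphate; 20 2-[3,4-bis(benzyloxy)phenyl]-4,4,5,5-tetramethyl-1,3,2-dioxaborolane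
Product: 21 (4S)-7,8-bis(benzyloxy)-2-[3,4-bis(benzyloxy)phenyl]-4-(penta-O-benzylcatechin-8-yl)-4H-chromene
Conditions: Pd(PPh3)4 (8 mol%), aq. Cs2CO3 (3 M), DMF, 50 °C, degassed
Reagents that add atoms: none
Why: Suzuki–Miyaura coupling of a lactone-derived ketene acetal phosphate (oxidative addition into the vinylic C–OP bond) with the aryl boronate should form the C2–aryl bond of the flav-2-ene under mildly basic conditions that do not touch C4.

**Step 15**
Reactants: 21 (4S)-7,8-bis(benzyloxy)-2-[3,4-bis(benzyloxy)phenyl]-4-(penta-O-benzylcatechin-8-yl)-4H-chromene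
Product: 23 (2R,3S,4S)-nona-O-benzyl-mesquitol-(4α→8)-catechin bearing a free upper 3-OH, via C3 alkylborane 22 (not isolated)
Conditions: BH3·THF (4 equiv), THF, 0 °C → rt; then 3 M NaOH, 30% H2O2, 0 °C → rt
Reagents that add atoms: hydrogen peroxide, OO (borane–THF, B.C1CCOC1, supplies only the boron of 22)
Why: Hydroboration–oxidation of a flav-2-ene, known to give 2,3-trans-flavan-3-ols: boron adds to C3 (β to the ring oxygen, remote from the C2 aryl) and hydrogen to C2 in a syn fashion on the face opposite the pseudo-axial C4 aryl group, and oxidation with retention should give the 2,3-trans-3,4-trans alcohol, so C2 (R) and C3 (S) are set by substrate control from C4.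

**Step 16**
Reactants: 23 (2R,3S,4S)-nona-O-benzyl-mesquitol-(4α→8)-catechin bearing a free upper 3-OH
Product: 24 mesquitol-(4α→8)-catechin (CNP0231186.1)
Conditions: H2 (1 atm), 20% Pd(OH)2/C, THF/MeOH (1:1), rt; filtration and concentration under Ar
Reagents that add atoms: none
Why: Catalytic hydrogenolysis of the nine benzyl ethers under neutral conditions that are expected to leave the cyclic benzylic C2–O1 bond, the C4–aryl bond and all five stereocentres intact, as in the debenzylation of protected oligomeric flavan-3-ols.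

**Compound list**
1 | (+)-catechin | Oc1cc(O)c2c(c1)O[C@H](c1ccc(O)c(O)c1)[C@@H](O)C2 | starting material
2 | 5,7,3',4'-tetra-O-benzylcatechin | c1c(OCc2ccccc2)cc(OCc2ccccc2)c2c1O[C@H](c1ccc(OCc3ccccc3)c(OCc3ccccc3)c1)[C@@H](O)C2 | intermediate
3 | 8-bromo-5,7,3',4'-tetra-O-benzylcatechin | Brc1c(OCc2ccccc2)cc(OCc2ccccc2)c2c1O[C@H](c1ccc(OCc3ccccc3)c(OCc3ccccc3)c1)[C@@H](O)C2 | intermediate
4 | 8-bromo-3,5,7,3',4'-penta-O-benzylcatechin | Brc1c(OCc2ccccc2)cc(OCc2ccccc2)c2c1O[C@H](c1ccc(OCc3ccccc3)c(OCc3ccccc3)c1)[C@@H](OCc1ccccc1)C2 | intermediate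
5 | 8-lithio-3,5,7,3',4'-penta-O-benzylcatechin | [Li]c1c(OCc2ccccc2)cc(OCc2ccccc2)c2c1O[C@H](c1ccc(OCc3ccccc3)c(OCc3ccccc3)c1)[C@@H](OCc1ccccc1)C2 | intermediate (not isolated)
6 | 8-formyl-3,5,7,3',4'-penta-O-benzylcatechin | O=Cc1c(OCc2ccccc2)cc(OCc2ccccc2)c2c1O[C@H](c1ccc(OCc3ccccc3)c(OCc3ccccc3)c1)[C@@H](OCc1ccccc1)C2 | intermediate
7 | 2',3'-dihydroxyacetophenone | CC(=O)c1cccc(O)c1O | starting material
8 | 2',3'-bis(benzyloxy)acetophenone | CC(=O)c1cccc(OCc2ccccc2)c1OCc1ccccc1 | intermediate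
9 | 6'-bromo-2',3'-bis(benzyloxy)acetophenone | CC(=O)c1c(Br)ccc(OCc2ccccc2)c1OCc1ccccc1 | intermediate
10 | 1-[6-bromo-2,3-bis(benzyloxy)phenyl]-3-hydroxy-3-(penta-O-benzylcatechin-8-yl)propan-1-one (aldol adduct, carbinol epimers) | O=C(CC(O)c1c(OCc2ccccc2)cc(OCc2ccccc2)c2c1O[C@H](c1ccc(OCc3ccccc3)c(OCc3ccccc3)c1)[C@@H](OCc1ccccc1)C2)c1c(Br)ccc(OCc2ccccc2)c1OCc1ccccc1 | intermediate (not isolated)
11 | (E)-1-[6-bromo-2,3-bis(benzyloxy)phenyl]-3-(penta-O-benzylcatechin-8-yl)prop-2-en-1-one | O=C(/C=C/c1c(OCc2ccccc2)cc(OCc2ccccc2)c2c1O[C@H](c1ccc(OCc3ccccc3)c(OCc3ccccc3)c1)[C@@H](OCc1ccccc1)C2)c1c(Br)ccc(OCc2ccccc2)c1OCc1ccccc1 | intermediate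
12 | (E)-1-[2,3-bis(benzyloxy)-6-(pinacolboryl)phenyl]-3-(penta-O-benzylcatechin-8-yl)prop-2-en-1-one | O=C(/C=C/c1c(OCc2ccccc2)cc(OCc2ccccc2)c2c1O[C@H](c1ccc(OCc3ccccc3)c(OCc3ccccc3)c1)[C@@H](OCc1ccccc1)C2)c1c(B2OC(C)(C)C(C)(C)O2)ccc(OCc2ccccc2)c1OCc1ccccc1 | intermediate
13 | (3S)-6,7-bis(benzyloxy)-3-(penta-O-benzylcatechin-8-yl)indan-1-one | O=C1C[C@H](c2c(OCc3ccccc3)cc(OCc3ccccc3)c3c2O[C@H](c2ccc(OCc4ccccc4)c(OCc4ccccc4)c2)[C@@H](OCc2ccccc2)C3)c2ccc(OCc3ccccc3)c(OCc3ccccc3)c12 | intermediate (key-step precursor)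
14 | Criegee adduct of 13 (1-hydroxy-1-(3-chlorobenzoylperoxy)indane, C1 epimers) | OC1(OOC(=O)c2cccc(Cl)c2)C[C@H](c2c(OCc3ccccc3)cc(OCc3ccccc3)c3c2O[C@H](c2ccc(OCc4ccccc4)c(OCc4ccccc4)c2)[C@@H](OCc2ccccc2)C3)c2ccc(OCc3ccccc3)c(OCc3ccccc3)c12 | intermediate (not isolated)
15 | (4S)-7,8-bis(benzyloxy)-4-(penta-O-benzylcatechin-8-yl)chroman-2-one | O=C1C[C@H](c2c(OCc3ccccc3)cc(OCc3ccccc3)c3c2O[C@H](c2ccc(OCc4ccccc4)c(OCc4ccccc4)c2)[C@@H](OCc2ccccc2)C3)c2ccc(OCc3ccccc3)c(OCc3ccccc3)c2O1 | intermediate (key-step product)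
16 | potassium enolate of 15 | [K+].[O-]C1=C[C@H](c2c(OCc3ccccc3)cc(OCc3ccccc3)c3c2O[C@H](c2ccc(OCc4ccccc4)c(OCc4ccccc4)c2)[C@@H](OCc2ccccc2)C3)c2ccc(OCc3ccccc3)c(OCc3ccccc3)c2O1 | intermediate (not isolated)
17 | (4S)-7,8-bis(benzyloxy)-4-(penta-O-benzylcatechin-8-yl)-4H-chromen-2-yl diphenyl phosphate | O=P(Oc1ccccc1)(Oc1ccccc1)OC1=C[C@H](c2c(OCc3ccccc3)cc(OCc3ccccc3)c3c2O[C@H](c2ccc(OCc4ccccc4)c(OCc4ccccc4)c2)[C@@H](OCc2ccccc2)C3)c2ccc(OCc3ccccc3)c(OCc3ccccc3)c2O1 | intermediate
18 | 4-bromocatechol | Oc1ccc(Br)cc1O | starting material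
19 | 4-bromo-1,2-bis(benzyloxy)benzene | Brc1ccc(OCc2ccccc2)c(OCc2ccccc2)c1 | intermediate
20 | 2-[3,4-bis(benzyloxy)phenyl]-4,4,5,5-tetramethyl-1,3,2-dioxaborolane | CC1(C)OB(OC1(C)C)c1ccc(OCc2ccccc2)c(OCc2ccccc2)c1 | intermediate
21 | (4S)-7,8-bis(benzyloxy)-2-[3,4-bis(benzyloxy)phenyl]-4-(penta-O-benzylcatechin-8-yl)-4H-chromene | C1(c2ccc(OCc3ccccc3)c(OCc3ccccc3)c2)=C[C@H](c2c(OCc3ccccc3)cc(OCc3ccccc3)c3c2O[C@H](c2ccc(OCc4ccccc4)c(OCc4ccccc4)c2)[C@@H](OCc2ccccc2)C3)c2ccc(OCc3ccccc3)c(OCc3ccccc3)c2O1 | intermediate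
22 | (2S,3S,4S)-3-boranyl flavan (C3 alkylborane of 21) | c1ccccc1COc1ccc([C@H]2Oc3c(ccc(OCc5ccccc5)c3OCc3ccccc3)[C@@H](c3c(OCc5ccccc5)cc(OCc5ccccc5)c4c3O[C@H](c3ccc(OCc5ccccc5)c(OCc5ccccc5)c3)[C@@H](OCc3ccccc3)C4)[C@@H]2B)cc1OCc1ccccc1 | intermediate (not isolated)
23 | (2R,3S,4S)-7,8,3',4'-tetra-O-benzylmesquitol-(4α→8)-3,5,7,3',4'-penta-O-benzylcatechin | c1ccccc1COc1ccc([C@H]2Oc3c(ccc(OCc5ccccc5)c3OCc3ccccc3)[C@@H](c3c(OCc5ccccc5)cc(OCc5ccccc5)c4c3O[C@H](c3ccc(OCc5ccccc5)c(OCc5ccccc5)c3)[C@@H](OCc3ccccc3)C4)[C@@H]2O)cc1OCc1ccccc1 | intermediate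
24 | mesquitol-(4α→8)-catechin, (2R,3S,4S)-2-(3,4-dihydroxyphenyl)-4-[(2R,3S)-2-(3,4-dihydroxyphenyl)-3,5,7-trihydroxychroman-8-yl]chroman-3,7,8-triol | Oc1ccc([C@H]2Oc3c(ccc(O)c3O)[C@@H](c3c(O)cc(O)c4c3O[C@H](c3ccc(O)c(O)c3)[C@@H](O)C4)[C@@H]2O)cc1O | target

**Step count and risks**
Total steps: 16. Longest linear sequence: 12 steps (1, 2, 3, 4, 7, 8, 9, 10, 11, 14, 15, 16, from (+)-catechin).

Most likely to fail:

Step 10. Addition of the peracid to the hindered, donor-deactivated ketone may be slower than electrophilic hydroxylation of the lower A ring at its free C6 position, so that over-oxidation consumes material before the aryl shift occurs. The fallback leaves the route at 4 and rejoins it at 15 without any peracid. The aryllithium 5 made from 4 is quenched with 2-isopropoxy-4,4,5,5-tetramethyl-1,3,2-dioxaborolane to give 8-(pinacolboryl)-3,5,7,3',4'-penta-O-benzylcatechin F1. Purchased daphnetin (7,8-dihydroxycoumarin) is benzylated (BnBr, K2CO3, DMF) to 7,8-bis(benzyloxy)coumarin F2. Rh-catalysed asymmetric 1,4-addition of F1 to F2 (Rh(acac)(C2H4)2, (R)-Segphos, dioxane/H2O, 60 °C) should then give 15 directly, with the lactone oxygen in place from the start and C4 set by the ligand.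

Step 9. Protonolysis of the aryl–rhodium intermediate (loss of boron without ring closure) may outrun insertion into the enone, whose β-carbon carries a 2,6-dioxygenated aryl group, and facial selectivity may be poor. The fallback leaves at 11 and rejoins at 13. Pd-catalysed reductive cyclisation of 11 (Pd(OAc)2, PPh3, HCO2Na, DMF, 80 °C) should give 13 together with its C3 epimer, the (3R)-indanone F3. The mixture is converted into the trimethylsilyl enol ether F4 (LiHMDS, TMSCl, THF, −78 °C) and dehydrogenated by Saegusa–Ito oxidation (Pd(OAc)2, MeCN) to 6,7-bis(benzyloxy)-3-(penta-O-benzylcatechin-8-yl)inden-1-one F5. Ligand-controlled copper hydride conjugate reduction (Cu(OAc)2, (R)-DTBM-Segphos, PMHS, t-BuOH, toluene) then returns 13, the stereocentre being set by hydride delivery instead of C–C bond formation.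

Step 11. The aryl ester enolate may fragment to a ketene and a phenoxide before it is phosphorylated, or the ketene acetal phosphate may hydrolyse before coupling. The fallback leaves at 15 and rejoins at 21. Aminolysis of 15 with N,O-dimethylhydroxylamine hydrochloride and AlMe3 (CH2Cl2, 0 °C → rt) gives the phenolic Weinreb amide F6. Three equivalents of 3,4-bis(benzyloxy)phenyllithium F7 (from 19 with n-BuLi, THF, −78 °C; one equivalent is consumed by the phenol) convert F6 through its stable chelated adduct into the 2-hydroxyaryl ketone F8 without over-addition. Cyclodehydration of F8 through its hemiketal (PPTS, toluene, 4 Å sieves, 60 °C) gives 21.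

**Further compounds**
F1 | step 10 | 8-(pinacolboryl)-3,5,7,3',4'-penta-O-benzylcatechin | CC1(C)OB(OC1(C)C)c1c(OCc2ccccc2)cc(OCc2ccccc2)c2c1O[C@H](c1ccc(OCc3ccccc3)c(OCc3ccccc3)c1)[C@@H](OCc1ccccc1)C2
F2 | step 10 | 7,8-bis(benzyloxy)coumarin | O=C1C=Cc2ccc(OCc3ccccc3)c(OCc3ccccc3)c2O1
F3 | step 9 | (3R)-6,7-bis(benzyloxy)-3-(penta-O-benzylcatechin-8-yl)indan-1-one | O=C1C[C@@H](c2c(OCc3ccccc3)cc(OCc3ccccc3)c3c2O[C@H](c2ccc(OCc4ccccc4)c(OCc4ccccc4)c2)[C@@H](OCc2ccccc2)C3)c2ccc(OCc3ccccc3)c(OCc3ccccc3)c12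
F4 | step 9 | 6,7-bis(benzyloxy)-1-(penta-O-benzylcatechin-8-yl)-3-(trimethylsilyloxy)-1H-indene (C1 epimer mixture) | C[Si](C)(C)OC1=CC(c2c(OCc3ccccc3)cc(OCc3ccccc3)c3c2O[C@H](c2ccc(OCc4ccccc4)c(OCc4ccccc4)c2)[C@@H](OCc2ccccc2)C3)c2ccc(OCc3ccccc3)c(OCc3ccccc3)c12
F5 | step 9 | 6,7-bis(benzyloxy)-3-(penta-O-benzylcatechin-8-yl)inden-1-one | O=C1C=C(c2c(OCc3ccccc3)cc(OCc3ccccc3)c3c2O[C@H](c2ccc(OCc4ccccc4)c(OCc4ccccc4)c2)[C@@H](OCc2ccccc2)C3)c2ccc(OCc3ccccc3)c(OCc3ccccc3)c12
F6 | step 11 | (3S)-3-[3,4-bis(benzyloxy)-2-hydroxyphenyl]-N-methoxy-N-methyl-3-(penta-O-benzylcatechin-8-yl)propanamide | CON(C)C(=O)C[C@H](c1c(OCc2ccccc2)cc(OCc2ccccc2)c2c1O[C@H](c1ccc(OCc3ccccc3)c(OCc3ccccc3)c1)[C@@H](OCc1ccccc1)C2)c1ccc(OCc2ccccc2)c(OCc2ccccc2)c1O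
F7 | step 11 | 3,4-bis(benzyloxy)phenyllithium | [Li]c1ccc(OCc2ccccc2)c(OCc2ccccc2)c1
F8 | step 11 | (3S)-3-[3,4-bis(benzyloxy)-2-hydroxyphenyl]-1-[3,4-bis(benzyloxy)phenyl]-3-(penta-O-benzylcatechin-8-yl)propan-1-one | O=C(C[C@H](c1c(OCc2ccccc2)cc(OCc2ccccc2)c2c1O[C@H](c1ccc(OCc3ccccc3)c(OCc3ccccc3)c1)[C@@H](OCc1ccccc1)C2)c1ccc(OCc2ccccc2)c(OCc2ccccc2)c1O)c1ccc(OCc2ccccc2)c(OCc2ccccc2)c1
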